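**Plan**

1. Locants used throughout: carbocycle C1 (CHOH)–C2H2–C3H=C4(C15H3)–C5 (CHOAc)–C6 (CH–O of the lactone)–C7–C8 (CHOAng)–C9H2–C10(=C14H2); lactone C11(=C13H2)–C12(=O)–O–C6; the target is (1S,3E,5S,6R,7S,8S).
2. Retrosynthesis: (i) the ten-membered ring is opened at the sp3–sp2 bond C2–C3 to a 2,3-seco bis-iodide (primary C2–I, E-alkenyl C3–I; O1 as TBS ether, C11=C13 masked as its Me2NH adduct); (ii) the C8–O angelate (Mitsunobu, inversion) and C7–C8 (Zn Barbier) are cut to bromomethyl-butenolide 15 and aldehyde 24; (iii) C5–C6 (vinylogous Mukaiyama aldol) and C1–C10 (alkenyllithium plus Weinreb amide) are cut to simple pieces.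
3. Forward: the butenolide ring is made first (silyloxyfuran plus iodo-enal), the Barbier union turns it into the trans-fused α-methylene-γ-lactone, and the ten-membered ring is closed last at C2–C3 by nickel-catalysed reductive coupling of the two C–I bonds.
4. Enabling feature: C1 is a homoallylic carbinol of the E-C3=C4 olefin, so ring bond C2–C3 joins a primary carbon β to O1 to a vinylic CH and can be made by alkyl–alkenyl reductive elimination with the olefin geometry preset; the trans-fused five-membered lactone on C6–C7 carries both chain arms (from C5 and from C8) and folds them toward each other.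
5. Stereochemistry: 5S/6R from the catalyst-controlled anti vinylogous aldol; 7S (anti to the C6 arm) and 8R from the chair Barbier transition state, with 8R inverted to 8S by the Mitsunobu esterification that installs the angelate; 1S from CBS reduction; 3E from syn-carboalumination/iodination, retained in the coupling; the C13 amine and O1 silyl helpers come off in steps 20 and 21.

Key step: step 19

Assumption: the (R,R)-bisphosphoramide of step 6 is taken to give the (5R,1'S) anti adduct, by analogy with its behaviour toward aryl and alkenyl aldehydes; if the sense is reversed its mirror image is used.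

Step 1
Reactants: 1 furan-3-ylmethanol
Product: 2 3-{[(4-methoxyphenyl)methoxy]methyl}furan
Conditions: NaH, 4-methoxybenzyl chloride, Bu4NI (cat.), THF, 0 °C to rt
Reagents that add atoms: 4-methoxybenzyl chloride, COc1ccc(CCl)cc1
Why: Williamson etherification; the 4-methoxybenzyl ether is inert to the lithiation of step 2 and is removed oxidatively in step 8 without touching the acetate.

Step 2
Reactants: 2 3-{[(4-methoxyphenyl)methoxy]methyl}furan
Product: 5 3-{[(4-methoxyphenyl)methoxy]methyl}furan-2(5H)-one, via 2-lithiofuran 3 (not isolated), via lithium furylborate 4 (not isolated)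
Conditions: n-BuLi, THF, −78 to −20 °C; B(OMe)3, −78 °C to rt; 30% H2O2, 0 °C to rt
Reagents that add atoms: hydrogen peroxide, OO
Why: The ether oxygen directs lithiation to C2 of the furan (directed metalation), and borylation followed by peroxide oxidation of the C–B bond gives the 2-hydroxyfuran, which tautomerises to the conjugated butenolide.

Step 3
Reactants: 5 3-{[(4-methoxyphenyl)methoxy]methyl}furan-2(5H)-one
Product: 6 tert-butyl[(3-{[(4-methoxyphenyl)methoxy]methyl}furan-2-yl)oxy]dimethylsilane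
Conditions: TBSOTf, Et3N, CH2Cl2, 0 °C
Reagents that add atoms: tert-butyldimethylsilyl trifluoromethanesulfonate, CC(C)(C)[Si](C)(C)OS(=O)(=O)C(F)(F)F
Why: Soft enolisation with O-silylation aromatises the butenolide to the 2-silyloxyfuran, the dienoxysilane needed for a vinylogous Mukaiyama aldol.

Step 4
Reactants: 7 prop-2-yn-1-ol
Product: 9 (2E)-3-iodo-2-methylprop-2-en-1-ol, via alkenylalane 8 (not isolated)
Conditions: AlMe3 (3 equiv), Cp2ZrCl2 (0.25 equiv), CH2Cl2, 0 °C to rt; I2, THF, −30 to 0 °C; aq. K2CO3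
Reagents that add atoms: trimethylaluminium, C[Al](C)C; iodine, II
Why: Negishi zirconium-catalysed carboalumination adds CH3 and Al syn across the alkyne with CH3 on the internal carbon, and iodinolysis with retention gives the E-alkenyl iodide that becomes C3=C4 with its C15 methyl.

Step 5
Reactants: 9 (2E)-3-iodo-2-methylprop-2-en-1-ol
Product: 10 (2E)-3-iodo-2-methylprop-2-enal
Conditions: MnO2, CH2Cl2, rt
Reagents that add atoms: none
Why: Chemoselective MnO2 oxidation of the allylic alcohol gives the enal without touching the alkenyl iodide or the olefin geometry.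

Step 6
Reactants: 6 tert-butyl[(3-{[(4-methoxyphenyl)methoxy]methyl}furan-2-yl)oxy]dimethylsilane; 10 (2E)-3-iodo-2-methylprop-2-enal
Product: 12 (5R)-5-[(1S,2E)-1-hydroxy-3-iodo-2-methylprop-2-en-1-yl]-3-{[(4-methoxyphenyl)methoxy]methyl}furan-2(5H)-one, via trichlorosilyl ether 11 (not isolated)
Conditions: SiCl4 (1.1 equiv), (R,R)-BINAM-derived bisphosphoramide (5 mol %), i-Pr2NEt (10 mol %), CH2Cl2, −78 °C; aq. NaHCO3
Reagents that add atoms: none
Why: Lewis-base-activated SiCl4 vinylogous Mukaiyama aldol: the phosphoramide-bound silicon cation activates the enal, the silyloxyfuran attacks through its γ-carbon in an open transition state that leads to the anti C5/C6 adduct, and the chiral bisphosphoramide selects the aldehyde face so that 5S and 6R are set together.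

Step 7
Reactants: 12 (5R)-5-[(1S,2E)-1-hydroxy-3-iodo-2-methylprop-2-en-1-yl]-3-{[(4-methoxyphenyl)methoxy]methyl}furan-2(5H)-one
Product: 13 (1S,2E)-3-iodo-1-[(2R)-4-{[(4-methoxyphenyl)methoxy]methyl}-5-oxo-2,5-dihydrofuran-2-yl]-2-methylprop-2-en-1-yl acetate
Conditions: Ac2O, pyridine, CH2Cl2, 0 °C
Reagents that add atoms: acetic anhydride, CC(=O)OC(C)=O
Why: O-acylation puts the final C5 acetate in place, where it also protects O5 through the fragment union; pyridine alone is used because stronger bases would eliminate the acetate by E1cB to a γ-ylidene butenolide.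

Step 8
Reactants: 13 (1S,2E)-3-iodo-1-[(2R)-4-{[(4-methoxyphenyl)methoxy]methyl}-5-oxo-2,5-dihydrofuran-2-yl]-2-methylprop-2-en-1-yl acetate
Product: 14 (1S,2E)-1-[(2R)-4-(hydroxymethyl)-5-oxo-2,5-dihydrofuran-2-yl]-3-iodo-2-methylprop-2-en-1-yl acetate
Conditions: DDQ, CH2Cl2/pH 7 buffer, 0 °C to rt
Reagents that add atoms: none
Why: Oxidative cleavage of the 4-methoxybenzyl ether by DDQ (hydride abstraction, hydrolysis of the oxocarbenium ion) frees the primary allylic alcohol under neutral conditions.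

Step 9
Reactants: 14 (1S,2E)-1-[(2R)-4-(hydroxymethyl)-5-oxo-2,5-dihydrofuran-2-yl]-3-iodo-2-methylprop-2-en-1-yl acetate
Product: 15 (1S,2E)-1-[(2R)-4-(bromomethyl)-5-oxo-2,5-dihydrofuran-2-yl]-3-iodo-2-methylprop-2-en-1-yl acetate
Conditions: CBr4, PPh3, CH2Cl2, 0 °C
Reagents that add atoms: carbon tetrabromide, BrC(Br)(Br)Br
Why: Appel bromination converts the primary allylic alcohol into the allylic bromide by SN2 displacement of the alkoxyphosphonium ion under neutral conditions that the base-sensitive δ-acetoxy butenolide tolerates.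

Step 10
Reactants: 16 3-bromobut-3-en-1-ol
Product: 17 [(3-bromobut-3-en-1-yl)oxy](triethyl)silane
Conditions: TESCl, imidazole, CH2Cl2, 0 °C
Reagents that add atoms: chlorotriethylsilane, CC[Si](CC)(CC)Cl
Why: Silylation of the primary alcohol as a TES ether, which survives t-BuLi and borane and is oxidised directly in step 15.

Step 11
Reactants: 17 [(3-bromobut-3-en-1-yl)oxy](triethyl)silane; 18 2-chloro-N-methoxy-N-methylacetamide
Product: 20 1-chloro-3-methylidene-5-[(triethylsilyl)oxy]pentan-2-one, via alkenyllithium 19 (not isolated)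
Conditions: t-BuLi (2.1 equiv), Et2O, −78 °C; 18, −78 to −40 °C; aq. NH4Cl
Reagents that add atoms: none
Why: Bromine–lithium exchange gives the 2-lithio-1-alkene, whose addition to the Weinreb amide forms C1–C10 and stops at the ketone because the chelated tetrahedral adduct persists until work-up (Weinreb ketone synthesis).

Step 12
Reactants: 20 1-chloro-3-methylidene-5-[(triethylsilyl)oxy]pentan-2-one
Product: 21 (2R)-1-chloro-3-methylidene-5-[(triethylsilyl)oxy]pentan-2-ol
Conditions: (R)-Me-CBS oxazaborolidine (0.2 equiv), BH3·SMe2, THF, −30 °C; MeOH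
Reagents that add atoms: none
Why: CBS reduction: with the α-branched alkenyl group as the large and CH2Cl as the small substituent, the (R)-oxazaborolidine–borane complex delivers hydride to the ketone face that gives the (2R)-chlorohydrin, which is the 1S centre of the target.

Step 13
Reactants: 21 (2R)-1-chloro-3-methylidene-5-[(triethylsilyl)oxy]pentan-2-ol
Product: 22 (2R)-1-iodo-3-methylidene-5-[(triethylsilyl)oxy]pentan-2-ol
Conditions: NaI (5 equiv), 2-butanone, 80 °C
Reagents that add atoms: sodium iodide, [Na+].[I-]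
Why: Finkelstein exchange on the unhindered chlorohydrin, driven by precipitation of NaCl, provides the primary iodide needed as radical precursor at C2.

Step 14
Reactants: 22 (2R)-1-iodo-3-methylidene-5-[(triethylsilyl)oxy]pentan-2-ol
Product: 23 tert-butyl{[(2R)-1-iodo-3-methylidene-5-[(triethylsilyl)oxy]pentan-2-yl]oxy}dimethylsilane
Conditions: TBSOTf, 2,6-lutidine, CH2Cl2, −78 °C
Reagents that add atoms: tert-butyldimethylsilyl trifluoromethanesulfonate, CC(C)(C)[Si](C)(C)OS(=O)(=O)C(F)(F)F
Why: Silylation with TBSOTf protects O1 as a TBS ether that is orthogonal to the primary TES ether and inert to all steps up to the final fluoride deprotection.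

Step 15
Reactants: 23 tert-butyl{[(2R)-1-iodo-3-methylidene-5-[(triethylsilyl)oxy]pentan-2-yl]oxy}dimethylsilane
Product: 24 (4R)-4-{[tert-butyl(dimethyl)silyl]oxy}-5-iodo-3-methylidenepentanal
Conditions: (COCl)2, DMSO, CH2Cl2, −78 to −40 °C; Et3N, −78 to 0 °C
Reagents that add atoms: none
Why: Swern oxidation applied directly to the primary TES ether, which the chlorosulfonium reagent cleaves in situ while the secondary TBS ether stays, gives the β,γ-unsaturated aldehyde, used at once to avoid conjugation.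

Step 16
Reactants: 15 (1S,2E)-1-[(2R)-4-(bromomethyl)-5-oxo-2,5-dihydrofuran-2-yl]-3-iodo-2-methylprop-2-en-1-yl acetate; 24 (4R)-4-{[tert-butyl(dimethyl)silyl]oxy}-5-iodo-3-methylidenepentanal
Product: 26 (1R,3E,5S,6R,7S,8R)-5-acetoxy-1-[tert-butyl(dimethyl)silyloxy]-8-hydroxy-2,3-diiodo-2,3-secogermacra-3,10(14),11(13)-trien-12,6-olide, via allylzinc bromide 25 (not isolated)
Conditions: Zn dust, THF/sat. aq. NH4Cl, 0 °C to rt
Reagents that add atoms: none
Why: Zn Barbier allylation: the 2-(acyl)allylzinc reacts at its γ-carbon C7 on the face anti to the C6 side chain (trans lactone, 7S) through a closed chair transition state with the aldehyde chain equatorial, which gives the 8R carbinol and shifts the double bond to C11=C13.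

Step 17
Reactants: 26 (1R,3E,5S,6R,7S,8R)-5-acetoxy-1-[tert-butyl(dimethyl)silyloxy]-8-hydroxy-2,3-diiodo-2,3-secogermacra-3,10(14),11(13)-trien-12,6-olide; 27 angelic acid [(2Z)-2-methylbut-2-enoic acid]
Product: 28 (1R,3E,5S,6R,7S,8S)-5-acetoxy-8-angeloyloxy-1-[tert-butyl(dimethyl)silyloxy]-2,3-diiodo-2,3-secogermacra-3,10(14),11(13)-trien-12,6-olide
Conditions: PPh3, DIAD, 27 (3 equiv), toluene, 0 °C to rt
Reagents that add atoms: none
Why: Mitsunobu esterification: angelate displaces the alkoxyphosphonium ion of the 8R alcohol by SN2 with inversion to 8S, and since the acid is used as the nucleophile and never activated as an acyl donor its Z geometry is not put at risk.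

Step 18
Reactants: 28 (1R,3E,5S,6R,7S,8S)-5-acetoxy-8-angeloyloxy-1-[tert-butyl(dimethyl)silyloxy]-2,3-diiodo-2,3-secogermacra-3,10(14),11(13)-trien-12,6-olide
Product: 29 (1R,3E,5S,6R,7S,8S)-5-acetoxy-8-angeloyloxy-1-[tert-butyl(dimethyl)silyloxy]-13-(dimethylamino)-2,3-diiodo-2,3-secogermacra-3,10(14)-dien-12,6-olide (C11 epimers)
Conditions: Me2NH (2 M in THF, 1.2 equiv), THF, 0 °C
Reagents that add atoms: dimethylamine, CNC
Why: Aza-Michael addition of the amine to the α-methylene lactone, much faster than to the trisubstituted angelate, masks the acrylate against radical or organonickel addition in step 19; the temporary C11 centre is of no consequence.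

Step 19
Reactants: 29 (1R,3E,5S,6R,7S,8S)-5-acetoxy-8-angeloyloxy-1-[tert-butyl(dimethyl)silyloxy]-13-(dimethylamino)-2,3-diiodo-2,3-secogermacra-3,10(14)-dien-12,6-olide (C11 epimers)
Product: 30 (1S,3E,5S,6R,7S,8S)-5-acetoxy-8-angeloyloxy-1-[tert-butyl(dimethyl)silyloxy]-13-(dimethylamino)germacra-3,10(14)-dien-12,6-olide (C11 epimers)
Conditions: NiBr2(dme) (30 mol %), 4,4'-di-tert-butyl-2,2'-bipyridine (35 mol %), Mn powder (4 equiv), NaI (0.5 equiv), DMA, 30 °C; 29 added by syringe pump over 12 h to 2 mM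
Reagents that add atoms: none
Why: Proposed new method: zerovalent nickel (bipyridine-ligated, regenerated by Mn) inserts into the alkenyl C3–I bond with retention, the primary C2–I bond is opened by halogen abstraction to the C2 radical, this radical is captured at the same nickel centre, and C(sp3)–C(sp2) reductive elimination from the trivalent nickel species forms C2–C3 and releases monovalent nickel. The closest known reaction type is the nickel-catalysed reductive cross-electrophile coupling of alkenyl halides with primary alkyl halides, known intermolecularly and for small rings; what is new is its use to close a ten-membered carbocycle. The ring closes by radical capture and reductive elimination through an eleven-membered nickelacycle and not by exo or endo radical addition to a π bond, so no Baldwin-type constraint applies. No stereocentre is created: the E geometry of C3=C4 is that of the alkenyl iodide because insertion and elimination are both retentive, and C1, which is β to the radical carbon, is untouched. The step needs sp2/sp3 cross-selectivity, given by the two different activation modes (two-electron insertion against radical formation), and ring closure over oligomerisation, given by slow addition to millimolar concentration and by the turn that the trans-fused lactone at C6–C7 imposes on the two arms. Mn is used in place of Zn so that no β-silyloxy alkylzinc, prone to elimination, can form, and the amine mask keeps the acrylate out of radical and organonickel addition.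

Step 20
Reactants: 30 (1S,3E,5S,6R,7S,8S)-5-acetoxy-8-angeloyloxy-1-[tert-butyl(dimethyl)silyloxy]-13-(dimethylamino)germacra-3,10(14)-dien-12,6-olide (C11 epimers)
Product: 32 (1S,3E,5S,6R,7S,8S)-5-acetoxy-8-angeloyloxy-1-[tert-butyl(dimethyl)silyloxy]germacra-3,10(14),11(13)-trien-12,6-olide, via ammonium iodide 31 (not isolated)
Conditions: MeI (10 equiv), THF, rt; then sat. aq. NaHCO3, rt
Reagents that add atoms: none
Why: Quaternisation followed by base-induced E1cB (Hofmann-type) loss of trimethylamine regenerates the C11=C13 methylene, the standard unmasking of amine adducts of α-methylene lactones.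

Step 21
Reactants: 32 (1S,3E,5S,6R,7S,8S)-5-acetoxy-8-angeloyloxy-1-[tert-butyl(dimethyl)silyloxy]germacra-3,10(14),11(13)-trien-12,6-olide
Product: 33 (1S,3E,5S,6R,7S,8S)-5-acetoxy-8-angeloyloxy-1-hydroxygermacra-3,10(14),11(13)-trien-12,6-olide (CNP0115054.1)
Conditions: HF·pyridine, pyridine, THF, 0 °C to rt
Reagents that add atoms: none
Why: Buffered fluoride cleavage of the allylic TBS ether (Si–F bond formation) frees O1–H without acyl migration or transannular reaction and gives the target.

**Compound list**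

1 | furan-3-ylmethanol | OCc1ccoc1 | starting material
2 | 3-{[(4-methoxyphenyl)methoxy]methyl}furan | COc1ccc(COCc2ccoc2)cc1 | intermediate
3 | 2-lithio-3-{[(4-methoxyphenyl)methoxy]methyl}furan | [Li]c1occc1COCc1ccc(OC)cc1 | intermediate
4 | lithium trimethoxy(3-{[(4-methoxyphenyl)methoxy]methyl}furan-2-yl)borate | [Li+].CO[B-](OC)(OC)c1occc1COCc1ccc(OC)cc1 | intermediate
5 | 3-{[(4-methoxyphenyl)methoxy]methyl}furan-2(5H)-one | COc1ccc(COCC2=CCOC2=O)cc1 | intermediate
6 | tert-butyl[(3-{[(4-methoxyphenyl)methoxy]methyl}furan-2-yl)oxy]dimethylsilane | CC(C)(C)[Si](C)(C)Oc1occc1COCc1ccc(OC)cc1 | intermediate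
7 | prop-2-yn-1-ol | C#CCO | starting material
8 | dimethylaluminium (2E)-3-(dimethylalumanyl)-2-methylprop-2-en-1-olate | C[Al](C)OC/C(C)=C/[Al](C)C | intermediate
9 | (2E)-3-iodo-2-methylprop-2-en-1-ol | OC/C(C)=C/I | intermediate
10 | (2E)-3-iodo-2-methylprop-2-enal | O=C/C(C)=C/I | intermediate
11 | O-trichlorosilyl ether of 12 | COc1ccc(COCC2=C[C@H]([C@@H](O[Si](Cl)(Cl)Cl)/C(C)=C/I)OC2=O)cc1 | intermediate
12 | (5R)-5-[(1S,2E)-1-hydroxy-3-iodo-2-methylprop-2-en-1-yl]-3-{[(4-methoxyphenyl)methoxy]methyl}furan-2(5H)-one | COc1ccc(COCC2=C[C@H]([C@@H](O)/C(C)=C/I)OC2=O)cc1 | intermediate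
13 | (1S,2E)-3-iodo-1-[(2R)-4-{[(4-methoxyphenyl)methoxy]methyl}-5-oxo-2,5-dihydrofuran-2-yl]-2-methylprop-2-en-1-yl acetate | COc1ccc(COCC2=C[C@H]([C@@H](OC(C)=O)/C(C)=C/I)OC2=O)cc1 | intermediate
14 | (1S,2E)-1-[(2R)-4-(hydroxymethyl)-5-oxo-2,5-dihydrofuran-2-yl]-3-iodo-2-methylprop-2-en-1-yl acetate | OCC1=C[C@H]([C@@H](OC(C)=O)/C(C)=C/I)OC1=O | intermediate
15 | (1S,2E)-1-[(2R)-4-(bromomethyl)-5-oxo-2,5-dihydrofuran-2-yl]-3-iodo-2-methylprop-2-en-1-yl acetate | BrCC1=C[C@H]([C@@H](OC(C)=O)/C(C)=C/I)OC1=O | intermediate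
16 | 3-bromobut-3-en-1-ol | C=C(Br)CCO | starting material
17 | [(3-bromobut-3-en-1-yl)oxy](triethyl)silane | C=C(Br)CCO[Si](CC)(CC)CC | intermediate
18 | 2-chloro-N-methoxy-N-methylacetamide | CON(C)C(=O)CCl | starting material
19 | {4-[(triethylsilyl)oxy]but-1-en-2-yl}lithium | [Li]C(=C)CCO[Si](CC)(CC)CC | intermediate
20 | 1-chloro-3-methylidene-5-[(triethylsilyl)oxy]pentan-2-one | C=C(CCO[Si](CC)(CC)CC)C(=O)CCl | intermediate
21 | (2R)-1-chloro-3-methylidene-5-[(triethylsilyl)oxy]pentan-2-ol | C=C(CCO[Si](CC)(CC)CC)[C@@H](O)CCl | intermediate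
22 | (2R)-1-iodo-3-methylidene-5-[(triethylsilyl)oxy]pentan-2-ol | C=C(CCO[Si](CC)(CC)CC)[C@@H](O)CI | intermediate
23 | tert-butyl{[(2R)-1-iodo-3-methylidene-5-[(triethylsilyl)oxy]pentan-2-yl]oxy}dimethylsilane | C=C(CCO[Si](CC)(CC)CC)[C@@H](O[Si](C)(C)C(C)(C)C)CI | intermediate
24 | (4R)-4-{[tert-butyl(dimethyl)silyl]oxy}-5-iodo-3-methylidenepentanal | O=CCC(=C)[C@@H](O[Si](C)(C)C(C)(C)C)CI | intermediate
25 | allylzinc bromide from 15: bromo({(5R)-5-[(1S,2E)-1-acetoxy-3-iodo-2-methylprop-2-en-1-yl]-2-oxo-2,5-dihydrofuran-3-yl}methyl)zinc | Br[Zn]CC1=C[C@H]([C@@H](OC(C)=O)/C(C)=C/I)OC1=O | intermediate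
26 | (1R,3E,5S,6R,7S,8R)-5-acetoxy-1-[tert-butyl(dimethyl)silyloxy]-8-hydroxy-2,3-diiodo-2,3-secogermacra-3,10(14),11(13)-trien-12,6-olide | C=C1C(=O)O[C@@H]([C@H](/C(=C/I)C)OC(C)=O)[C@@H]1[C@H](O)CC(=C)[C@@H](O[Si](C)(C)C(C)(C)C)CI | intermediate
27 | angelic acid, (2Z)-2-methylbut-2-enoic acid | C/C=C(/C)C(=O)O | starting material
28 | (1R,3E,5S,6R,7S,8S)-5-acetoxy-8-angeloyloxy-1-[tert-butyl(dimethyl)silyloxy]-2,3-diiodo-2,3-secogermacra-3,10(14),11(13)-trien-12,6-olide | C=C1C(=O)O[C@@H]([C@H](/C(=C/I)C)OC(C)=O)[C@@H]1[C@@H](OC(=O)/C(C)=C\C)CC(=C)[C@@H](O[Si](C)(C)C(C)(C)C)CI | intermediate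
29 | (1R,3E,5S,6R,7S,8S)-5-acetoxy-8-angeloyloxy-1-[tert-butyl(dimethyl)silyloxy]-13-(dimethylamino)-2,3-diiodo-2,3-secogermacra-3,10(14)-dien-12,6-olide, C11 epimers | CN(C)CC1C(=O)O[C@@H]([C@H](/C(=C/I)C)OC(C)=O)[C@@H]1[C@@H](OC(=O)/C(C)=C\C)CC(=C)[C@@H](O[Si](C)(C)C(C)(C)C)CI | intermediate
30 | (1S,3E,5S,6R,7S,8S)-5-acetoxy-8-angeloyloxy-1-[tert-butyl(dimethyl)silyloxy]-13-(dimethylamino)germacra-3,10(14)-dien-12,6-olide, C11 epimers | CN(C)CC1C(=O)O[C@@H]2[C@@H]1[C@@H](OC(=O)/C(C)=C\C)CC(=C)[C@@H](O[Si](C)(C)C(C)(C)C)C/C=C(\C)[C@@H]2OC(C)=O | intermediate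
31 | N,N,N-trimethylammonium iodide of 30 (13-trimethylammonio) | C[N+](C)(C)CC1C(=O)O[C@@H]2[C@@H]1[C@@H](OC(=O)/C(C)=C\C)CC(=C)[C@@H](O[Si](C)(C)C(C)(C)C)C/C=C(\C)[C@@H]2OC(C)=O.[I-] | intermediate
32 | (1S,3E,5S,6R,7S,8S)-5-acetoxy-8-angeloyloxy-1-[tert-butyl(dimethyl)silyloxy]germacra-3,10(14),11(13)-trien-12,6-olide | C=C1C(=O)O[C@@H]2[C@@H]1[C@@H](OC(=O)/C(C)=C\C)CC(=C)[C@@H](O[Si](C)(C)C(C)(C)C)C/C=C(\C)[C@@H]2OC(C)=O | intermediate
33 | (1S,3E,5S,6R,7S,8S)-5-acetoxy-8-angeloyloxy-1-hydroxygermacra-3,10(14),11(13)-trien-12,6-olide (CNP0115054.1) | C=C1C(=O)O[C@@H]2[C@@H]1[C@@H](OC(=O)/C(C)=C\C)CC(=C)[C@@H](O)C/C=C(\C)[C@@H]2OC(C)=O | target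

**Step count**

Total steps: 21. Longest linear sequence: 13 steps (steps 1, 2, 3, 6, 7, 8, 9, 16, 17, 18, 19, 20, 21).

**Steps most likely to fail**

1. Step 19 (Proposed new method). What may go wrong: premature reduction of either carbon–iodine bond, oligomerisation in place of ring closure, or insertion of low-valent nickel into the C5 allylic acetate. The fallback uses known chemistry, copper-catalysed borylation of a primary alkyl iodide and a B-alkyl Suzuki–Miyaura macrocyclisation; it sets out from 23 and comes back to the route at 30. CuI/PPh3/LiOMe with B2pin2 in DMF should convert 23 into the pinacol boronate tert-butyl{[(2S)-3-methylidene-1-(pinacolboryl)-5-[(triethylsilyl)oxy]pentan-2-yl]oxy}dimethylsilane F1. Direct Swern oxidation as in step 15 should give the boryl aldehyde F2. Zn Barbier union with 15 as in step 16 should give the 8R alcohol F3, Mitsunobu esterification with 27 the angelate F4, and dimethylamine addition the masked seco-boronate F5. Pd(OAc)2/SPhos with K3PO4 in THF/H2O at 60 °C under slow addition should then close C2–C3 between the alkylboronate and the alkenyl iodide, which tolerates the allylic acetate, and give 30.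

2. Step 6. What may go wrong: poor facial or anti/syn selectivity with the 3-substituted silyloxyfuran, or ionisation of its alkoxymethyl arm by the Lewis acid.

3. Step 17. What may go wrong: elimination across C7–C8, incomplete inversion at the hindered carbinol, or Z to E drift of the angelate. The fallback separates the inversion from the acylation; it sets out from 26 and comes back at 28. Mitsunobu reaction with the more acidic chloroacetic acid should give the inverted (8S)-chloroacetate F6. Et3N in MeOH at 0 °C should remove the chloroacetate selectively beside the acetate and give the (8S)-alcohol F7. Acylation with retention by the mixed anhydride of 27 and 2,4,6-trichlorobenzoyl chloride (Yamaguchi-type, Et3N, toluene, 80 °C) should then give 28.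

**Further compounds**

F1 | step 19 | tert-butyl{[(2S)-3-methylidene-1-(4,4,5,5-tetramethyl-1,3,2-dioxaborolan-2-yl)-5-[(triethylsilyl)oxy]pentan-2-yl]oxy}dimethylsilane | C=C(CCO[Si](CC)(CC)CC)[C@@H](O[Si](C)(C)C(C)(C)C)CB1OC(C)(C)C(C)(C)O1
F2 | step 19 | (4S)-4-{[tert-butyl(dimethyl)silyl]oxy}-3-methylidene-5-(4,4,5,5-tetramethyl-1,3,2-dioxaborolan-2-yl)pentanal | O=CCC(=C)[C@@H](O[Si](C)(C)C(C)(C)C)CB1OC(C)(C)C(C)(C)O1
F3 | step 19 | (1S,3E,5S,6R,7S,8R)-5-acetoxy-1-[tert-butyl(dimethyl)silyloxy]-8-hydroxy-3-iodo-2-(4,4,5,5-tetramethyl-1,3,2-dioxaborolan-2-yl)-2,3-secogermacra-3,10(14),11(13)-trien-12,6-olide | C=C1C(=O)O[C@@H]([C@H](/C(=C/I)C)OC(C)=O)[C@@H]1[C@H](O)CC(=C)[C@@H](O[Si](C)(C)C(C)(C)C)CB1OC(C)(C)C(C)(C)O1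
F4 | step 19 | (1S,3E,5S,6R,7S,8S)-5-acetoxy-8-angeloyloxy-1-[tert-butyl(dimethyl)silyloxy]-3-iodo-2-(4,4,5,5-tetramethyl-1,3,2-dioxaborolan-2-yl)-2,3-secogermacra-3,10(14),11(13)-trien-12,6-olide | C=C1C(=O)O[C@@H]([C@H](/C(=C/I)C)OC(C)=O)[C@@H]1[C@@H](OC(=O)/C(C)=C\C)CC(=C)[C@@H](O[Si](C)(C)C(C)(C)C)CB1OC(C)(C)C(C)(C)O1
F5 | step 19 | (1S,3E,5S,6R,7S,8S)-5-acetoxy-8-angeloyloxy-1-[tert-butyl(dimethyl)silyloxy]-13-(dimethylamino)-3-iodo-2-(4,4,5,5-tetramethyl-1,3,2-dioxaborolan-2-yl)-2,3-secogermacra-3,10(14)-dien-12,6-olide, C11 epimers | CN(C)CC1C(=O)O[C@@H]([C@H](/C(=C/I)C)OC(C)=O)[C@@H]1[C@@H](OC(=O)/C(C)=C\C)CC(=C)[C@@H](O[Si](C)(C)C(C)(C)C)CB1OC(C)(C)C(C)(C)O1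
F6 | step 17 | (1R,3E,5S,6R,7S,8S)-5-acetoxy-1-[tert-butyl(dimethyl)silyloxy]-8-(chloroacetoxy)-2,3-diiodo-2,3-secogermacra-3,10(14),11(13)-trien-12,6-olide | C=C1C(=O)O[C@@H]([C@H](/C(=C/I)C)OC(C)=O)[C@@H]1[C@@H](OC(=O)CCl)CC(=C)[C@@H](O[Si](C)(C)C(C)(C)C)CI
F7 | step 17 | (1R,3E,5S,6R,7S,8S)-5-acetoxy-1-[tert-butyl(dimethyl)silyloxy]-8-hydroxy-2,3-diiodo-2,3-secogermacra-3,10(14),11(13)-trien-12,6-olide | C=C1C(=O)O[C@@H]([C@H](/C(=C/I)C)OC(C)=O)[C@@H]1[C@@H](O)CC(=C)[C@@H](O[Si](C)(C)C(C)(C)C)CI
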